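**Plan**

- Numbering: ring A is the chlorinated hydroxyquinone; ring B is the cyclohexanone (C1 quaternary, C2 and C6 the CHMe carbons, C3 the carbonyl carbon, C4 and C5 methylenes); the chain runs from C1' on ring A to C5' on C1.
- Cuts, in retrosynthetic order: ring A back to a 4-chlororesorcinol (C–O at the carbon para to the phenol); C3'–C4' (alkenylzinc plus aldehyde); aryl–C1' (aryllithium plus propargylic bromide); C4'–C5' (one-carbon homologation of a formyl group); last, C1–C2 and C5–C6 of ring B.
- Enabling feature: the C6–C1–C2 stereotriad of ring B with C5' on C1 is the pattern of the formyl-endo Diels–Alder adduct of (E)-2-methylbut-2-enal, whose formyl carbon is C5'. The C3 carbonyl travels as the silyl enol ether of the diene, and C4 carries a phenylsulfanyl group that fixes the regiochemistry and is removed later.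
- Forward order: ring B by cycloaddition, C4' by Wittig homologation, the arene-bearing C1'–C3' unit joined at C3'–C4', sulfur and silyl groups removed, ring A oxidised to the hydroxyquinone last.
- Stereochemistry: C1, C2 and C6 from the cycloaddition (catalyst face selection, endo rule, alkene geometries); the E olefin from syn-hydrozirconation; (S)-C4' from a ligand-controlled alkenylzinc addition.

Key step: step 4

Assumption: the facial sense of the (S)-oxazaborolidinium catalyst (step 4) and of the (S)-amino thiol ligand (step 12) is taken from the usual binding models; if either delivers the opposite face, its enantiomer is used with no other change.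

**Route**

Step 1
Reactants: 1 thiophenol; 2 1-bromobutan-2-one
Product: 3 1-(phenylsulfanyl)butan-2-one
Conditions: Et3N, CH2Cl2, 0 °C to rt
Reagents that add atoms: none
Why: SN2 displacement of the activated primary α-bromo ketone by the thiolate is fast and clean under a mild amine base (S-alkylation).

Step 2
Reactants: 3 1-(phenylsulfanyl)butan-2-one
Product: 5 2-(phenylsulfanyl)pent-1-en-3-one, via Mannich base 4 (not isolated)
Conditions: (CH2O)n, PhNHMe·CF3CO2H, THF, 65 °C; used at once
Reagents that add atoms: paraformaldehyde (as formaldehyde), C=O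
Why: Acid-mediated enolisation runs toward the sulfur-bearing methylene, the iminium ion is trapped there and the Mannich base loses the amine to give the conjugated enone (Mannich methylenation), which is silylated immediately because it dimerises on standing.

Step 3
Reactants: 5 2-(phenylsulfanyl)pent-1-en-3-one
Product: 6 (3Z)-3-[(tert-butyldimethylsilyl)oxy]-2-(phenylsulfanyl)penta-1,3-diene
Conditions: TBSOTf, Et3N, CH2Cl2, −78 to 0 °C
Reagents that add atoms: tert-butyldimethylsilyl trifluoromethanesulfonate, CC(C)(C)[Si](C)(C)OS(=O)(=O)C(F)(F)F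
Why: Soft enolisation can only occur on the ethyl side and should give the Z enol ether, with the methyl cis to oxygen and therefore pointing outward in the s-cis diene (silyl enol ether formation).

Step 4
Reactants: 6 (3Z)-3-[(tert-butyldimethylsilyl)oxy]-2-(phenylsulfanyl)penta-1,3-diene; 7 tiglic aldehyde, (E)-2-methylbut-2-enal
Product: 8 (1S,2S,6R)-3-[(tert-butyldimethylsilyl)oxy]-1,2,6-trimethyl-4-(phenylsulfanyl)cyclohex-3-ene-1-carbaldehyde
Conditions: (S)-3,3-diphenyl-1-(o-tolyl)tetrahydro-1H,3H-pyrrolo[1,2-c][1,3,2]oxazaborole + HNTf2 (20 mol % each), 6 (1.5 equiv), CH2Cl2, −78 to −40 °C; Et3N quench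
Reagents that add atoms: none
Why: The N-protonated oxazaborolidine binds the formyl oxygen of 7, supported by a formyl C–H···O contact, and lowers the LUMO so that diene 6 adds in a concerted, asynchronous, suprafacial [4+2] cycloaddition; the CH2 terminus (future C5, activated through the sulfur-bearing carbon) bonds to the β-carbon (C6) ahead of the methyl-bearing terminus (future C2) to the α-carbon (C1). The closest known reaction type is the cationic oxazaborolidine-catalysed enantioselective Diels–Alder reaction of 2-substituted enals with 2-silyloxy dienes, combined with the sulfur-over-oxygen regiocontrol known for 2-alkoxy-3-arylthio dienes. Ring B closes intermolecularly, C1–C2 and C5–C6 forming in the same step as a [4+2] annulation with no ring or tether present beforehand. The C1/C6 relationship follows from the E geometry of 7 (the two methyls stay cis), C2 from the Z enol ether (methyl outside the s-cis diene) together with the formyl-endo transition state, which puts the C2 methyl cis to the formyl carbon, and the absolute configuration from the catalyst, whose phenyl group shields one face of the s-trans enal so that the diene adds to the Re face of the α-carbon. The step needs regio-, endo and facial selectivity: the first is secured by the phenylsulfanyl group and the terminal methyl, which act together against the siloxy group; the second by secondary overlap of the formyl group with an acyclic diene that has no bridging methylene; the third by the catalyst.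

Step 5
Reactants: 8 (1S,2S,6R)-3-[(tert-butyldimethylsilyl)oxy]-1,2,6-trimethyl-4-(phenylsulfanyl)cyclohex-3-ene-1-carbaldehyde
Product: 9 (1R,2S,6R)-3-[(tert-butyldimethylsilyl)oxy]-1-(2-methoxyethenyl)-1,2,6-trimethyl-4-(phenylsulfanyl)cyclohex-3-ene (E/Z mixture; ring geometry as in 8)
Conditions: Ph3P(CH2OMe)Cl, KN(SiMe3)2, THF, 0 to 40 °C
Reagents that add atoms: (methoxymethyl)triphenylphosphonium chloride, COC[P+](c1ccccc1)(c1ccccc1)c1ccccc1.[Cl-]
Why: The non-stabilised ylide adds even to neopentyl-type aldehydes, the quaternary α-carbon cannot epimerise and the silyl enol ether and vinyl sulfide are inert to the base (Wittig methoxymethylenation as one-carbon homologation).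

Step 6
Reactants: 9 (1R,2S,6R)-3-[(tert-butyldimethylsilyl)oxy]-1-(2-methoxyethenyl)-1,2,6-trimethyl-4-(phenylsulfanyl)cyclohex-3-ene
Product: 10 2-[(1S,2S,6R)-1,2,6-trimethyl-3-oxo-4-(phenylsulfanyl)cyclohexyl]acetaldehyde (both C4 epimers)
Conditions: 1 M HCl, THF, 0 °C to rt
Reagents that add atoms: water, O
Why: Dilute acid protonates both enol ethers on carbon (enol ether hydrolysis), turning the methyl enol ether into the C4' aldehyde and the silyl enol ether, protonated at the sulfur-bearing C4 because oxygen stabilises the cation better than sulfur, into the C3 ketone, under conditions too mild to enolise toward C2.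

Step 7
Reactants: 11 orcinol, 5-methylbenzene-1,3-diol
Product: 12 4-chloro-5-methylbenzene-1,3-diol
Conditions: SO2Cl2 (1.0 equiv), Et2O, 0 °C
Reagents that add atoms: sulfuryl chloride, O=S(=O)(Cl)Cl
Why: Electrophilic aromatic chlorination of the resorcinol takes place para to one hydroxyl and ortho to the other, and the minor 2-chloro isomer and dichloride should be removable by crystallisation.

Step 8
Reactants: 12 4-chloro-5-methylbenzene-1,3-diol
Product: 13 2-chloro-1,5-bis(methoxymethoxy)-3-methylbenzene
Conditions: MOMCl, i-Pr2NEt, CH2Cl2, 0 °C to rt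
Reagents that add atoms: chloromethyl methyl ether, COCCl
Why: O-Alkylation of both phenols gives the bis(methoxymethyl) ether, the directing group best suited to the metalation that follows (acetal protection).

Step 9
Reactants: 13 2-chloro-1,5-bis(methoxymethoxy)-3-methylbenzene; 14 1-bromobut-2-yne
Product: 16 2-(but-2-yn-1-yl)-4-chloro-1,3-bis(methoxymethoxy)-5-methylbenzene, via aryllithium 15 (not isolated)
Conditions: n-BuLi, THF, 0 °C; then added to 14 (2 equiv), THF, −78 to 0 °C
Reagents that add atoms: none
Why: Directed ortho-metalation occurs only between the two acetal oxygens (no hydrogen flanks the chlorine, so no aryne can form) and the aryllithium displaces the primary propargylic bromide by SN2; copper is left out because organocopper species favour SN2' attack to the allene, and inverse addition keeps the product methylene from being deprotonated.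

Step 10
Reactants: 16 2-(but-2-yn-1-yl)-4-chloro-1,3-bis(methoxymethoxy)-5-methylbenzene
Product: 17 2-(but-2-yn-1-yl)-4-chloro-5-methylbenzene-1,3-diol
Conditions: HCl (cat.), MeOH, 45 °C
Reagents that add atoms: none
Why: Acid-catalysed acetal exchange with methanol removes both methoxymethyl groups as dimethoxymethane, the isolated alkyne and aryl chloride being inert.

Step 11
Reactants: 17 2-(but-2-yn-1-yl)-4-chloro-5-methylbenzene-1,3-diol
Product: 18 [2-(but-2-yn-1-yl)-4-chloro-5-methyl-1,3-phenylene]bis(oxy)bis(tert-butyldimethylsilane)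
Conditions: TBSOTf, 2,6-lutidine, CH2Cl2, 0 °C
Reagents that add atoms: tert-butyldimethylsilyl trifluoromethanesulfonate, CC(C)(C)[Si](C)(C)OS(=O)(=O)C(F)(F)F
Why: Silyl triflate with a hindered pyridine silylates even the phenol flanked by chlorine and the side chain, giving aryl silyl ethers that tolerate zirconium hydride and organozinc reagents and come off later with buffered fluoride (phenol silylation).

Step 12
Reactants: 18 [2-(but-2-yn-1-yl)-4-chloro-5-methyl-1,3-phenylene]bis(oxy)bis(tert-butyldimethylsilane); 10 2-[(1S,2S,6R)-1,2,6-trimethyl-3-oxo-4-(phenylsulfanyl)cyclohexyl]acetaldehyde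
Product: 21 (2S,3S,4R)-3-[(2S,3E)-5-{2,6-bis[(tert-butyldimethylsilyl)oxy]-3-chloro-4-methylphenyl}-2-hydroxy-3-methylpent-3-en-1-yl]-2,3,4-trimethyl-6-(phenylsulfanyl)cyclohexan-1-one (both epimers at the sulfur-bearing carbon), via alkenylzirconocene chloride 19 (not isolated), via alkenyl(methyl)zinc 20 (not isolated)
Conditions: 18 (1.5 equiv), Cp2Zr(H)Cl, CH2Cl2, rt; Me2Zn, toluene, −65 °C; (S)-2-[1-(dimethylamino)ethyl]benzenethiol (10 mol %), then 10, −30 to 0 °C
Reagents that add atoms: none
Why: syn-Hydrozirconation, after equilibration, places zirconium on the methyl-bearing alkyne carbon and fixes the E geometry, transmetalation gives an alkenylzinc that adds to the aldehyde and not to the ketone, and the zinc amino thiolate directs it to the Re face of the formyl group so that (S)-C4' is set by reagent control (hydrozirconation–transmetalation followed by catalytic asymmetric alkenylzinc addition).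

Step 13
Reactants: 21 the allylic alcohol bearing the α-phenylsulfanyl ketone
Product: 22 (2S,3S,4R)-3-[(2S,3E)-5-{2,6-bis[(tert-butyldimethylsilyl)oxy]-3-chloro-4-methylphenyl}-2-hydroxy-3-methylpent-3-en-1-yl]-2,3,4-trimethylcyclohexan-1-one
Conditions: SmI2 (2.5 equiv), THF/MeOH, −78 °C
Reagents that add atoms: none
Why: Two single-electron transfers cleave the C–S bond next to the ketone within minutes at −78 °C and methanol protonates the samarium enolate at C4, leaving C2, the aryl chloride and the allylic alcohol untouched (reductive desulfurisation of an α-heterosubstituted ketone).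

Step 14
Reactants: 22 the desulfurised bis-silyl ether
Product: 23 (2S,3S,4R)-3-[(2S,3E)-5-(3-chloro-2,6-dihydroxy-4-methylphenyl)-2-hydroxy-3-methylpent-3-en-1-yl]-2,3,4-trimethylcyclohexan-1-one
Conditions: Bu4NF, AcOH, THF, 0 °C; used directly
Reagents that add atoms: none
Why: Fluoride cleaves aryl silyl ethers rapidly and the acetic acid buffer keeps the medium from enolising the C3 ketone toward C2 (desilylation).

Step 15
Reactants: 23 the free resorcinol
Product: 24 2-chloro-5-hydroxy-6-{(2E,4S)-4-hydroxy-3-methyl-5-[(1S,2S,6R)-1,2,6-trimethyl-3-oxocyclohexyl]pent-2-en-1-yl}-3-methylcyclohexa-2,5-diene-1,4-dione (CNP0469571.2)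
Conditions: (KO3S)2NO, KH2PO4, H2O/acetone, rt
Reagents that add atoms: potassium nitrosodisulfonate, [K+].[K+].[O]N(S(=O)(=O)[O-])S(=O)(=O)[O-]
Why: The nitrosodisulfonate radical oxidises the phenol flanked by chlorine at its free para position to the 1,4-quinone (Teuber oxidation), the second hydroxyl remaining as the 2-hydroxyquinone; oxidation through the other phenol leads to the same compound after tautomerisation, and the buffered neutral medium should spare the allylic alcohol and C2.

**Compound list**

1 | thiophenol (benzenethiol) | Sc1ccccc1 | starting material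
2 | 1-bromobutan-2-one | CCC(=O)CBr | starting material
3 | 1-(phenylsulfanyl)butan-2-one | CCC(=O)CSc1ccccc1 | intermediate
4 | 1-[methyl(phenyl)amino]-2-(phenylsulfanyl)pentan-3-one (Mannich base) | CCC(=O)C(CN(C)c1ccccc1)Sc1ccccc1 | intermediate (not isolated)
5 | 2-(phenylsulfanyl)pent-1-en-3-one | CCC(=O)C(=C)Sc1ccccc1 | intermediate
6 | (3Z)-3-[(tert-butyldimethylsilyl)oxy]-2-(phenylsulfanyl)penta-1,3-diene | C=C(Sc1ccccc1)/C(O[Si](C)(C)C(C)(C)C)=C/C | intermediate
7 | tiglic aldehyde, (E)-2-methylbut-2-enal | C/C=C(\C)C=O | starting material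
8 | (1S,2S,6R)-3-[(tert-butyldimethylsilyl)oxy]-1,2,6-trimethyl-4-(phenylsulfanyl)cyclohex-3-ene-1-carbaldehyde | O=C[C@@]1(C)[C@H](C)CC(Sc2ccccc2)=C(O[Si](C)(C)C(C)(C)C)[C@H]1C | intermediate
9 | (1R,2S,6R)-3-[(tert-butyldimethylsilyl)oxy]-1-(2-methoxyethenyl)-1,2,6-trimethyl-4-(phenylsulfanyl)cyclohex-3-ene, E/Z mixture | COC=C[C@@]1(C)[C@H](C)CC(Sc2ccccc2)=C(O[Si](C)(C)C(C)(C)C)[C@H]1C | intermediate
10 | 2-[(1S,2S,6R)-1,2,6-trimethyl-3-oxo-4-(phenylsulfanyl)cyclohexyl]acetaldehyde, C4 epimers | O=CC[C@@]1(C)[C@H](C)CC(Sc2ccccc2)C(=O)[C@H]1C | intermediate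
11 | orcinol, 5-methylbenzene-1,3-diol | Cc1cc(O)cc(O)c1 | starting material
12 | 4-chloro-5-methylbenzene-1,3-diol | Cc1cc(O)cc(O)c1Cl | intermediate
13 | 2-chloro-1,5-bis(methoxymethoxy)-3-methylbenzene | COCOc1cc(OCOC)c(Cl)c(C)c1 | intermediate
14 | 1-bromobut-2-yne | CC#CCBr | starting material
15 | [3-chloro-2,6-bis(methoxymethoxy)-4-methylphenyl]lithium | [Li]c1c(OCOC)cc(C)c(Cl)c1OCOC | intermediate (not isolated)
16 | 2-(but-2-yn-1-yl)-4-chloro-1,3-bis(methoxymethoxy)-5-methylbenzene | CC#CCc1c(OCOC)cc(C)c(Cl)c1OCOC | intermediate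
17 | 2-(but-2-yn-1-yl)-4-chloro-5-methylbenzene-1,3-diol | CC#CCc1c(O)cc(C)c(Cl)c1O | intermediate
18 | [2-(but-2-yn-1-yl)-4-chloro-5-methyl-1,3-phenylene]bis(oxy)bis(tert-butyldimethylsilane) | CC#CCc1c(O[Si](C)(C)C(C)(C)C)cc(C)c(Cl)c1O[Si](C)(C)C(C)(C)C | intermediate
19 | chlorobis(cyclopentadienyl)[(2E)-4-{2,6-bis[(tert-butyldimethylsilyl)oxy]-3-chloro-4-methylphenyl}but-2-en-2-yl]zirconium | CC(C)(C)[Si](C)(C)Oc1cc(C)c(Cl)c(O[Si](C)(C)C(C)(C)C)c1C/C=C(\C)[Zr](Cl)(C2C=CC=C2)C3C=CC=C3 | intermediate (not isolated)
20 | [(2E)-4-{2,6-bis[(tert-butyldimethylsilyl)oxy]-3-chloro-4-methylphenyl}but-2-en-2-yl](methyl)zinc | CC(C)(C)[Si](C)(C)Oc1cc(C)c(Cl)c(O[Si](C)(C)C(C)(C)C)c1C/C=C(\C)[Zn]C | intermediate (not isolated)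
21 | (2S,3S,4R)-3-[(2S,3E)-5-{2,6-bis[(tert-butyldimethylsilyl)oxy]-3-chloro-4-methylphenyl}-2-hydroxy-3-methylpent-3-en-1-yl]-2,3,4-trimethyl-6-(phenylsulfanyl)cyclohexan-1-one, C6 epimers | CC(C)(C)[Si](C)(C)Oc1cc(C)c(Cl)c(O[Si](C)(C)C(C)(C)C)c1C/C=C(\C)[C@@H](O)C[C@@]2(C)[C@H](C)CC(Sc3ccccc3)C(=O)[C@H]2C | intermediate
22 | (2S,3S,4R)-3-[(2S,3E)-5-{2,6-bis[(tert-butyldimethylsilyl)oxy]-3-chloro-4-methylphenyl}-2-hydroxy-3-methylpent-3-en-1-yl]-2,3,4-trimethylcyclohexan-1-one | CC(C)(C)[Si](C)(C)Oc1cc(C)c(Cl)c(O[Si](C)(C)C(C)(C)C)c1C/C=C(\C)[C@@H](O)C[C@@]2(C)[C@H](C)CCC(=O)[C@H]2C | intermediate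
23 | (2S,3S,4R)-3-[(2S,3E)-5-(3-chloro-2,6-dihydroxy-4-methylphenyl)-2-hydroxy-3-methylpent-3-en-1-yl]-2,3,4-trimethylcyclohexan-1-one | Cc1cc(O)c(C/C=C(\C)[C@@H](O)C[C@@]2(C)[C@H](C)CCC(=O)[C@H]2C)c(O)c1Cl | intermediate
24 | 2-chloro-5-hydroxy-6-{(2E,4S)-4-hydroxy-3-methyl-5-[(1S,2S,6R)-1,2,6-trimethyl-3-oxocyclohexyl]pent-2-en-1-yl}-3-methylcyclohexa-2,5-diene-1,4-dione | CC1=C(Cl)C(=O)C(C/C=C(\C)[C@@H](O)C[C@@]2(C)[C@H](C)CCC(=O)[C@H]2C)=C(O)C1=O | target

**Totals and risks**

Total steps: 15. Longest linear sequence: 10 steps (steps 1–6, then 12–15); the arene branch (steps 7–11) joins at step 12.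

Most likely to fail:

1. Step 4. The strongly acidic boron cation may strip the silyl group from the diene or engage the enol ether terminus in a stepwise Michael addition before cycloaddition, and face discrimination with an α,β-disubstituted enal may be incomplete. Fallback: setting out from 6 and 7, the cycloaddition is run with the achiral Lewis acid Me2AlCl (1 equiv, CH2Cl2, −78 °C), which keeps the endo and sulfur-directed preferences and scavenges protic acid, to give the racemic endo adduct F1. The racemate is then resolved by preparative chromatography on a chiral stationary phase (amylose tris(3,5-dimethylphenylcarbamate), CO2/i-PrOH); the (1R,2R,6S) enantiomer F2 is set aside and the route is rejoined at 8.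

2. Step 12. Regiocontrol in the hydrozirconation may be incomplete, residual zirconium hydride may reduce the aldehyde, and the Lewis acidic zirconocene by-product may erode face control at a β-quaternary aliphatic aldehyde. Fallback: setting out from 18, hydrozirconation (Cp2Zr(H)Cl, CH2Cl2) followed by I2 at 0 °C gives the (E)-alkenyl iodide F3, which is purified free of its regioisomer. It is then joined to 10 by a Nozaki–Hiyama–Kishi coupling (CrCl2, NiCl2 (2 mol %), Et3N, THF/MeCN) in the presence of the chiral ligand N-{2-[(4R)-4-isopropyl-4,5-dihydro-1,3-oxazol-2-yl]-6-methylphenyl}methanesulfonamide (or its enantiomer, whichever delivers the Re face). The alkenylchromium species adds only to the aldehyde, and the route is rejoined at 21.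

3. Step 9. The aryllithium may attack the alkyne terminus (SN2') to give the allene, or the doubly activated methylene of the product may be deprotonated and react further. Fallback: setting out from 13, the aryllithium 15 is quenched with paraformaldehyde to give the benzylic alcohol F4, which is converted (MsCl, Et3N, LiCl, THF, 0 °C) into the benzylic chloride F5 and used cold. Copper-catalysed coupling with CH3C≡CMgBr (CuBr·SMe2 5 mol %, THF, 0 °C) then forms the benzyl–alkynyl bond at a centre where no allenic isomer can arise, and the route is rejoined at 16.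

**Further compounds**

F1 | step 4 | racemic endo adduct, (1S,2S,6R)- and (1R,2R,6S)-3-[(tert-butyldimethylsilyl)oxy]-1,2,6-trimethyl-4-(phenylsulfanyl)cyclohex-3-ene-1-carbaldehyde, 1:1 | O=C[C@@]1(C)[C@H](C)CC(Sc2ccccc2)=C(O[Si](C)(C)C(C)(C)C)[C@H]1C.O=C[C@]1(C)[C@@H](C)CC(Sc2ccccc2)=C(O[Si](C)(C)C(C)(C)C)[C@@H]1C
F2 | step 4 | (1R,2R,6S)-3-[(tert-butyldimethylsilyl)oxy]-1,2,6-trimethyl-4-(phenylsulfanyl)cyclohex-3-ene-1-carbaldehyde | O=C[C@]1(C)[C@@H](C)CC(Sc2ccccc2)=C(O[Si](C)(C)C(C)(C)C)[C@@H]1C
F3 | step 12 | {4-chloro-2-[(2E)-3-iodobut-2-en-1-yl]-5-methyl-1,3-phenylene}bis(oxy)bis(tert-butyldimethylsilane) | CC(C)(C)[Si](C)(C)Oc1cc(C)c(Cl)c(O[Si](C)(C)C(C)(C)C)c1C/C=C(\C)I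
F4 | step 9 | [3-chloro-2,6-bis(methoxymethoxy)-4-methylphenyl]methanol | OCc1c(OCOC)cc(C)c(Cl)c1OCOC
F5 | step 9 | 4-chloro-2-(chloromethyl)-1,3-bis(methoxymethoxy)-5-methylbenzene | ClCc1c(OCOC)cc(C)c(Cl)c1OCOC
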